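**Plan**
1. Retrosynthesis: the biaryl bond C6–C5′ between the two chromone units is cut first; each monomer is then cut in its pyranone ring at O1–C2 and C2–C3, back to a dihydroxyacetophenone and ethyl 3-phenylpropanoate.
2. Enabling feature: the bond lies ortho to the 7-OH of one unit (its para carbon C4a is the ring fusion) and para to the 8′-OH of the other, the carbons that carry phenoxyl spin density. The 7-OH is conjugated with C4=O through C4a (acidic, hard to oxidize); the 8′-OH is not (easier to oxidize), so the two free phenols take different roles in an oxidative coupling.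
3. Helper: a bromine at C8 of the 7-hydroxy unit blocks its more reactive ortho carbon so that only C6 can couple; hydrogenolysis removes it in the last step.
4. Forward: Claisen condensation and cyclodehydration build each pyranone ring (steps 1 and 3), bromination follows (step 2), an anodic dehydrogenative cross-coupling joins the halves (step 4), and debromination gives the target (step 5).
5. Stereochemistry: the target has no stereocenter, so nothing has to be set.

Key step: step 4

Remark: the biaryl axis carries one non-hydrogen ortho substituent on each ring (the 7-OH and the C4a′ ring fusion) and is assumed to rotate freely at room temperature, so the target is treated as achiral.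

**Step 1**
Reactants: 1 2′,4′-dihydroxyacetophenone; 2 ethyl 3-phenylpropanoate
Product: 4 7-hydroxy-2-(2-phenylethyl)-4H-chromen-4-one, via 1,3-diketone 3 (not isolated)
Conditions: LiN(SiMe3)2 (4.5 equiv), THF, −78 °C to rt; aq. HCl; then AcOH, cat. H2SO4, 100 °C
Reagents that add atoms: none
Why: Claisen condensation of the lithium enolate within the polyanion of 1 with ester 2 should give 1,3-diketone 3, and acid-catalysed cyclodehydration should close the pyranone through the 2-OH, the only hydroxyl ortho to the acyl group (the classical 1,3-diketone route to 2-substituted chromones).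

**Step 2**
Reactants: 4 7-hydroxy-2-(2-phenylethyl)-4H-chromen-4-one
Product: 5 8-bromo-7-hydroxy-2-(2-phenylethyl)-4H-chromen-4-one
Conditions: NBS (1.0 equiv), MeCN, 0 °C, dark
Reagents that add atoms: N-bromosuccinimide, O=C1CCC(=O)N1Br
Why: electrophilic aromatic bromination should go ortho to the 7-OH at C8, the carbon flanked by both ring oxygens and the kinetically preferred site of 7-hydroxychromones (comparable to C1 of 2-naphthol), so the more reactive ortho position is blocked and C6 stays open.

**Step 3**
Reactants: 6 2′,3′-dihydroxyacetophenone; 2 ethyl 3-phenylpropanoate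
Product: 8 8-hydroxy-2-(2-phenylethyl)-4H-chromen-4-one, via 1,3-diketone 7 (not isolated)
Conditions: LiN(SiMe3)2 (4.5 equiv), THF, −78 °C to rt; aq. HCl; then AcOH, cat. H2SO4, 100 °C
Reagents that add atoms: none
Why: the same Claisen condensation and acid-catalysed cyclodehydration as in step 1 should apply, the 2-OH ortho to the acyl group closing the pyranone and the 3-OH becoming the 8-OH of the chromone.

**Step 4**
Reactants: 5 8-bromo-7-hydroxy-2-(2-phenylethyl)-4H-chromen-4-one (3 equiv); 8 8-hydroxy-2-(2-phenylethyl)-4H-chromen-4-one (1 equiv)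
Product: 9 8-bromo-7-hydroxy-6-[8-hydroxy-4-oxo-2-(2-phenylethyl)-4H-chromen-5-yl]-2-(2-phenylethyl)-4H-chromen-4-one
Conditions: constant current (2 mA/cm2, 2.2 F per mol of 8), boron-doped diamond anode, Pt cathode, undivided cell, HFIP, 2,4,6-collidine (1 equiv per 5), Bu3NMe O3SOMe (0.05 M), 40 °C
Reagents that add atoms: none
Why: Proposed new method: anodic dehydrogenative cross-coupling of two acyl-deactivated chromone phenols, in which collidine ionizes only 5 (its 7-OH is para to C4a and thus conjugated with C4=O, and is further acidified by the 8-Br) while 8, whose 8-OH is not conjugated with the carbonyl and has the weaker O–H bond, is oxidized at the anode by proton-coupled electron transfer to an HFIP-solvated phenoxyl radical with its largest carbon spin density at the para carbon C5. This radical should add through C5 to C6 of the phenolate of 5, the radical anion so formed gives up a second electron, two tautomerizations restore both benzene rings, and the cathode reduces protons to H2; should 5 be oxidized first, hydrogen atom transfer from 8 would move the spin to 8 and give back the phenolate of 5. The closest known reaction types are the anodic dehydrogenative phenol–phenol cross-coupling at boron-doped diamond in HFIP, its base-assisted form for the homo-coupling of phenols with electron-withdrawing groups, and the classical oxidative phenol coupling with a bromine blocking group. No ring is closed and no stereocenter is formed, because the new axis has only the 7-OH and the ring-fusion carbon C4a of the other unit as ortho substituents. The step needs cross-coupling ahead of homo-coupling, which the different acidity and oxidizability of the two hydroxyls, the threefold excess of 5 and the low current density should secure. It also needs site selectivity, secured in 5 by the bromine at C8 and the quaternary C4a (only C6 is open ortho or para to the oxygen) and in 8 by the higher spin density of the para carbon C5 compared with the ortho carbon C7, as in the para-selective oxidative coupling of 2-alkoxyphenols.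

**Step 5**
Reactants: 9 8-bromo-7-hydroxy-6-[8-hydroxy-4-oxo-2-(2-phenylethyl)-4H-chromen-5-yl]-2-(2-phenylethyl)-4H-chromen-4-one
Product: 10 7-hydroxy-6-[8-hydroxy-4-oxo-2-(2-phenylethyl)-4H-chromen-5-yl]-2-(2-phenylethyl)-4H-chromen-4-one
Conditions: H2 (1 atm), Pd/C (10% palladium on carbon), NaOAc, EtOAc/MeOH, rt
Reagents that add atoms: none
Why: palladium-catalysed hydrogenolysis of the aryl C–Br bond (hydrodehalogenation) should outpace hydrogenation of the chromone C2=C3 bond, a vinylogous ester that survives the Pd/C hydrogenation used to turn 2-styrylchromones into 2-(2-phenylethyl)chromones, while NaOAc takes up the HBr.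

**Compound list**
1 | 2′,4′-dihydroxyacetophenone, 1-(2,4-dihydroxyphenyl)ethanone | CC(=O)c1ccc(O)cc1O | starting material
2 | ethyl 3-phenylpropanoate | CCOC(=O)CCc1ccccc1 | starting material
3 | 1-(2,4-dihydroxyphenyl)-5-phenylpentane-1,3-dione | O=C(CCc1ccccc1)CC(=O)c1ccc(O)cc1O | intermediate
4 | 7-hydroxy-2-(2-phenylethyl)-4H-chromen-4-one | O=c1cc(CCc2ccccc2)oc2cc(O)ccc12 | intermediate
5 | 8-bromo-7-hydroxy-2-(2-phenylethyl)-4H-chromen-4-one | O=c1cc(CCc2ccccc2)oc2c(Br)c(O)ccc12 | intermediate
6 | 2′,3′-dihydroxyacetophenone, 1-(2,3-dihydroxyphenyl)ethanone | CC(=O)c1cccc(O)c1O | starting material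
7 | 1-(2,3-dihydroxyphenyl)-5-phenylpentane-1,3-dione | O=C(CCc1ccccc1)CC(=O)c1cccc(O)c1O | intermediate
8 | 8-hydroxy-2-(2-phenylethyl)-4H-chromen-4-one | O=c1cc(CCc2ccccc2)oc2c(O)cccc12 | intermediate
9 | 8-bromo-7-hydroxy-6-[8-hydroxy-4-oxo-2-(2-phenylethyl)-4H-chromen-5-yl]-2-(2-phenylethyl)-4H-chromen-4-one | O=c1cc(CCc2ccccc2)oc2c(Br)c(O)c(-c3ccc(O)c4oc(CCc5ccccc5)cc(=O)c34)cc12 | intermediate
10 | 7-hydroxy-6-[8-hydroxy-4-oxo-2-(2-phenylethyl)-4H-chromen-5-yl]-2-(2-phenylethyl)-4H-chromen-4-one | O=c1cc(CCc2ccccc2)oc2cc(O)c(-c3ccc(O)c4oc(CCc5ccccc5)cc(=O)c34)cc12 | target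

**Totals**
Total step count: 5. Longest linear sequence: 4 steps (steps 1, 2, 4, 5).

**Steps most likely to fail**

Step 4 (proposed new method). The radical of 8 may dimerize through its para carbons instead of adding to the phenolate of 5, coupling may occur through the ortho carbon C7 of 8 or through oxygen, and the biaryl product may be oxidized further. The fallback is a Suzuki–Miyaura route of known chemistry that sets out from 1, 2 and 8 and comes back to the route at 10. Bromination of 1 (Br2, AcOH) para to the chelated 2-OH should give 1-(5-bromo-2,4-dihydroxyphenyl)ethanone F1. Claisen condensation with 2 under the conditions of step 1 gives 1-(5-bromo-2,4-dihydroxyphenyl)-5-phenylpentane-1,3-dione F2, and acid cyclodehydration gives 6-bromo-7-hydroxy-2-(2-phenylethyl)-4H-chromen-4-one F3. In parallel, 8 is benzylated (BnBr, K2CO3, DMF) to 8-(benzyloxy)-2-(2-phenylethyl)-4H-chromen-4-one F4. NBS in MeCN should brominate F4 para to the ether oxygen to give 8-(benzyloxy)-5-bromo-2-(2-phenylethyl)-4H-chromen-4-one F5. Miyaura borylation (bis(pinacolato)diboron, Pd(dppf)Cl2, KOAc, dioxane, 90 °C) gives 8-(benzyloxy)-2-(2-phenylethyl)-5-(4,4,5,5-tetramethyl-1,3,2-dioxaborolan-2-yl)-4H-chromen-4-one F6. Coupling of F3 with F6 (Pd(OAc)2, SPhos, K3PO4, toluene/water, 90 °C) gives 6-[8-(benzyloxy)-4-oxo-2-(2-phenylethyl)-4H-chromen-5-yl]-7-hydroxy-2-(2-phenylethyl)-4H-chromen-4-one F7, and hydrogenolysis of the benzyl ether (H2, Pd/C) gives 10.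

Step 2. Bromination may also take place at C6 or at C3 of the pyranone, or run on to a dibromide, so that the blocking group ends up in the wrong place. The fallback carries the bromine in from the start; it sets out from 2 and comes back to the route at 5. Purchased 2-bromobenzene-1,3-diol F8 is C-acetylated in a Nencki-type reaction (AcOH, BF3·OEt2, 90 °C) at the only activated ring position to give 1-(3-bromo-2,4-dihydroxyphenyl)ethanone F9, in which the bromine already sits between the two oxygens. Claisen condensation with 2 under the conditions of step 1 gives 1-(3-bromo-2,4-dihydroxyphenyl)-5-phenylpentane-1,3-dione F10, and acid cyclodehydration gives 5.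

Step 3. The catecholate polyanion of 6 may be poorly soluble and air-sensitive, so that C-acylation stays incomplete while the ester condenses with itself. The fallback replaces the intermolecular Claisen condensation by a Baker–Venkataraman acyl shift; it sets out from 6 and comes back to the route at 8. Acylation of both hydroxyls with 3-phenylpropanoyl chloride (pyridine, CH2Cl2) gives 3-acetyl-1,2-phenylene bis(3-phenylpropanoate) F11. KOtBu in THF should move the ortho acyl group from oxygen to the enolate carbon to give 2-hydroxy-3-(3-oxo-5-phenylpentanoyl)phenyl 3-phenylpropanoate F12. Cyclodehydration (AcOH, cat. H2SO4) gives 4-oxo-2-(2-phenylethyl)-4H-chromen-8-yl 3-phenylpropanoate F13, and mild methanolysis (K2CO3, MeOH) frees the phenol to give 8.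

**Further compounds**
F1 | step 4 | 1-(5-bromo-2,4-dihydroxyphenyl)ethanone | CC(=O)c1cc(Br)c(O)cc1O
F2 | step 4 | 1-(5-bromo-2,4-dihydroxyphenyl)-5-phenylpentane-1,3-dione | O=C(CCc1ccccc1)CC(=O)c1cc(Br)c(O)cc1O
F3 | step 4 | 6-bromo-7-hydroxy-2-(2-phenylethyl)-4H-chromen-4-one | O=c1cc(CCc2ccccc2)oc2cc(O)c(Br)cc12
F4 | step 4 | 8-(benzyloxy)-2-(2-phenylethyl)-4H-chromen-4-one | O=c1cc(CCc2ccccc2)oc2c(OCc3ccccc3)cccc12
F5 | step 4 | 8-(benzyloxy)-5-bromo-2-(2-phenylethyl)-4H-chromen-4-one | O=c1cc(CCc2ccccc2)oc2c(OCc3ccccc3)ccc(Br)c12
F6 | step 4 | 8-(benzyloxy)-2-(2-phenylethyl)-5-(4,4,5,5-tetramethyl-1,3,2-dioxaborolan-2-yl)-4H-chromen-4-one | O=c1cc(CCc2ccccc2)oc2c(OCc3ccccc3)ccc(B3OC(C)(C)C(C)(C)O3)c12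
F7 | step 4 | 6-[8-(benzyloxy)-4-oxo-2-(2-phenylethyl)-4H-chromen-5-yl]-7-hydroxy-2-(2-phenylethyl)-4H-chromen-4-one | O=c1cc(CCc2ccccc2)oc2cc(O)c(-c3ccc(OCc4ccccc4)c4oc(CCc5ccccc5)cc(=O)c34)cc12
F8 | step 2 | 2-bromobenzene-1,3-diol (2-bromoresorcinol, purchased) | Oc1cccc(O)c1Br
F9 | step 2 | 1-(3-bromo-2,4-dihydroxyphenyl)ethanone | CC(=O)c1ccc(O)c(Br)c1O
F10 | step 2 | 1-(3-bromo-2,4-dihydroxyphenyl)-5-phenylpentane-1,3-dione | O=C(CCc1ccccc1)CC(=O)c1ccc(O)c(Br)c1O
F11 | step 3 | 3-acetyl-1,2-phenylene bis(3-phenylpropanoate) | CC(=O)c1cccc(OC(=O)CCc2ccccc2)c1OC(=O)CCc1ccccc1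
F12 | step 3 | 2-hydroxy-3-(3-oxo-5-phenylpentanoyl)phenyl 3-phenylpropanoate | O=C(CCc1ccccc1)CC(=O)c1cccc(OC(=O)CCc2ccccc2)c1O
F13 | step 3 | 4-oxo-2-(2-phenylethyl)-4H-chromen-8-yl 3-phenylpropanoate | O=c1cc(CCc2ccccc2)oc2c(OC(=O)CCc3ccccc3)cccc12
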